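Count the turns.

all flasks: starting material 0.012 M
- birch: protic impurity 1.2 mM; precatalyst 12 µM; temperature 20 °C; run made earlier
- cedar: protic impurity 1.2 mM; precatalyst 48 µM; temperature 35 °C; run made earlier
- ash: protic impurity 2.4 mM; precatalyst 24 µM; temperature 20 °C; run made earlier
- midnight: protic impurity 1.20 mM; precatalyst 24 µM; temperature 25 °C; time 12 min
- dawn: protic impurity 1.20 mM; precatalyst 24 µM; temperature 45 °C; time 12 min

| run | time / min | product / % |
|---|---|---|
| birch | 3.00 | 5.6 |
| birch | 6.00 | 18.5 |
| birch | 8.00 | 27.0 |
| birch | 12.0 | 45.1 |
| birch | 15.0 | 54.0 |
| cedar | 0.667 | 13.0 |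
| cedar | 1.33 | 35.7 |
| cedar | 2.50 | 68.9 |
| cedar | 5.00 | 88.9 |
| cedar | 10.0 | 91.4 |
| ash | 3.00 | 11.0 |
| ash | 6.00 | 28.2 |
| ash | 8.00 | 41.8 |
| ash | 12.0 | 59.8 |
| ash | 15.0 | 68.5 |

(each reading ± 1 percentage point)



1. the flask that comes out highest in amount of product, in percent of the starting material charged, or "all alike" when all lie within 1.5 percentage points (midnight / dawn / all alike)
2. product at the end, in percent of the starting material charged, midnight
3. product at the end, in percent of the starting material charged, dawn

Cedar read 91.4% after 10.0 min. Its protic impurity was 10.0% of the starting material, so I assumed each equivalent of impurity costs one of starting material. That puts the ceiling at 90.0% of the charge for birch, cedar, midnight and dawn, and at 80.0% for ash.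

I also assumed a pseudo-first-order approach: the product still missing below the ceiling shrinks by the same factor in each equal stretch of time. So I counted turns, the natural log of the ceiling over what is still missing. This lumps the slow first minutes in with the rest. The readings at 12.0 min gave ash 1.38 turns and birch 0.695. Ash had twice birch's precatalyst at the same temperature, and also twice its protic impurity, which I had already put into its ceiling. It read twice the turns, so I let turns go with precatalyst and time.

Cedar's reading gave 1.45 turns in 2.50 min. Per unit of precatalyst and time, that is 2.53 times ash's pace. I spread that factor evenly over temperature. Midnight and dawn match ash in precatalyst and time, so midnight gets 1.88 turns, or 76.2%, and dawn gets 6.46 turns, or 89.9%.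

The forecast put dawn highest, with 79% for midnight and 89% for dawn, “unless the catalyst dies when hot”. My midnight figure was lower than the forecast's.

Midnight gave 82.2% and dawn 90.5%, so dawn came out highest.

    starting material + protic impurity → quenched substrate (k = 0.910 M⁻¹ s⁻¹, Ea = 44.0 kJ mol⁻¹)
    starting material + catalyst → catalyst + product (k = 200 M⁻¹ s⁻¹, Ea = 38.0 kJ mol⁻¹)
    precatalyst → catalyst (k = 0.00430 s⁻¹, Ea = 94.0 kJ mol⁻¹)
    (constants at 25 °C)

Midnight's product was higher than my figure or the forecast's, and it counts 2.45 turns against my 1.88. The neighbouring flask is dawn run at 20 °C. It has dawn's ceiling, and it has ash's precatalyst, temperature and time, so I gave it ash's 1.38 turns, which makes 67.4%. That flask gave 67.1% of product, with 23.2% of the starting material still there.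

The runs stem from a simulated flask for substances that don't exist, noise included.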